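**Numbering used below.** Lactone (target) numbering: O1, C2 (C=O), C3, C4, C5. Acetal numbering for the six-membered ring of 8, 17 and 18: O1, C2 (acetal), O3, C4 (C=O), C5, C6. Acetal C6 becomes lactone C5, acetal C5 becomes lactone C4, and the acetal carbonyl C4 becomes the carboxyl carbon.

## Analysis of the target

allo-Pertusaric acid (25) is a paraconic acid: a γ-butyrolactone with an exocyclic methylene on C3, a free carboxyl on C4 and an unbranched 14-oxopentadecyl chain on C5, thirteen CH2 groups ending in a methyl ketone. The only stereocenters are the neighbours C4 and C5; both are S, which puts the carboxyl and the chain on the same face of the ring (4,5-cis), the less stable arrangement. Once the methylene is in place, the C4–H is both α to the carboxyl and allylic to the conjugated alkene, so base can epimerise C4 or move the double bond into the ring. The α-methylene lactone is also a Michael acceptor, and the distal methyl ketone is enolisable and reacts with organometallic and carboxylating reagents. The synthesis is therefore hard in two places: the cis pair C4/C5 must be set under kinetic control in the right absolute sense, and the methylene must be introduced late without disturbing C4 or the ketone. The route rests on the unit O1–C5–C4–CO2H, a 3-hydroxy acid that can be tied up with an aldehyde as a 1,3-dioxan-4-one. The unsaturated form of that ring (8) is a cyclic β-alkoxyacrylate whose β-carbon is the future C5, whose α-carbon is the future C4 and whose ring carbonyl is the future carboxyl, so a single acetal carbon is the only source of chirality.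

## Retrosynthetic reasoning

**25 from 24 (unmasking the ketone).** The ketone is revealed last. The methylenation passes through conditions that carboxylate any enolisable ketone, so a free methyl ketone would acquire a β-keto acid and be methylenated as well. An oxygen ketal cannot serve as the mask, because it would be lost in the aqueous acid that frees the lactone (18 to 20). A 1,3-dithiane survives the organometallic step, the acid and the carboxylation. It is removed oxidatively under weakly acidic conditions that leave the conjugated methylene and C4 alone.

**24 from 20 via 21 and 23 (the C3=CH2 bond).** The exocyclic double bond is cut, and its carbon is 22. In the forward direction C3 is first carboxylated (21), which activates this position only. Condensation with 22 then gives the amino acid 23, which loses the extra carboxyl and the amine. The alkene is made this late because it would not survive a cuprate, and the weakly acidic final stage avoids base at the sensitive C4–H.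

**20 from 18 via 19 (the lactone C–O bond).** Opening the O1–C2 ester bond gives the hydroxy diacid 19. This is held as 18, in which O1 and the C4 carboxyl are bridged by the acetal carbon from 5 and the C2 carboxyl is a tert-butyl ester. Both stereocenters then sit in a six-membered ring next to a controlling tert-butyl group, and the two carboxyls are told apart. The forward step is a single acid treatment that breaks no bond to a stereocenter. Because the ring carbonyl of 18 becomes the exocyclic carboxyl of 20, a 5,6-trans acetal is a 4,5-cis lactone.

**18 from 8, 15 and 16 via 17 (the key disconnection).** Two C–C bonds are cut at the same two carbons that carry the stereocenters: C5–chain (lactone numbering) and C3–C4. This leaves the four-atom unit as the enantiopure dioxinone 8, the whole chain as the Grignard reagent 15, and C2/C3 as the bromo ester 16. The carboxyl carbon is present from the start at its final oxidation level. Cutting elsewhere (for example at C4–CO2H, or closing the lactone first) would leave the two centers to be set in separate operations. The forward reaction must add the chain to the β-carbon anti to the tert-butyl group and alkylate the resulting enolate 17 anti to the new chain before it can open by loss of the ring oxygen.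

**8 from 7, and 7 from 4 and 5 via 6; 4 from 3; 3 from 1 and 2.** The dioxinone ring is cut into the aldehyde 5 and the acylketene 6, which is released by thermal fragmentation of 4. Compound 4 comes from 1 and the one-carbon unit 2 via 3. The acetal center forms as a racemate (7) and is resolved once, on a small, cheap compound, to give 8. This is reliable and keeps the risk of the route in the key step.

**15 from 14, 13, 11 (via 12), and from 9 and 10.** The chain is cut between its second and third carbon counted from the ketone. The acetoacetate 10 supplies the methyl ketone and one CH2, and the dibromide 9 supplies twelve CH2 groups and the halide for the Grignard reagent. Alkylation gives 11, loss of the ester carbon via 12 gives 13, and thioketalisation gives 14.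

## Alternatives that were turned down

**Alternative 1:** enzymatic Baeyer–Villiger oxidation of a cyclobutanone.
- Disconnection: the lactone O1–C5 bond, with the C4 carboxyl carbon and the first two chain carbons held together as a cyclopentene.
- Forward key step: a monooxygenase of the cyclohexanone monooxygenase class inserts oxygen next to the bridgehead carbon of one enantiomer of racemic bicyclo[3.2.0]hept-2-en-6-one A1. The product is (1S,5R)-2-oxabicyclo[3.3.0]oct-6-en-3-one A2.
- For it: the lactone is formed directly, the absolute configuration comes from a catalyst and air, and the cis relationship in A2 is guaranteed by the ring fusion. On that last point it is stronger than the chosen route, where cis depends on a kinetic alkylation.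
- Against it: enzymes of this class usually turn the two enantiomers of A1 into regioisomeric lactones, so at most half of the material is A2 and a separation is still needed. That is no gain over a resolution.
- Against it: after cleavage of the ring alkene of A2 the two new carbonyl carbons must be differentiated. One becomes the C4 acid; the other must be extended by thirteen carbons including a masked ketone and then hydrogenated. The same late methylenation still follows, and whole-cell biocatalysis is required.
- Comparison: the chosen route attaches the complete chain in one bond formation and never has to distinguish two similar carbonyl groups. The linear sequence is shorter than the one that starts at A1.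

**Alternative 2:** silicon-tethered radical delivery of the carboxyl carbon.
- Disconnection: the bond between C4 and the carboxyl carbon.
- Forward key step: the α-silyl radical from tert-butyl (2E,4S)-4-{[(bromomethyl)dimethylsilyl]oxy}-18-oxononadec-2-enoate A3, generated in a tin hydride chain, adds 5-exo to the enoate β-carbon. The product is tert-butyl 2-[(4S,5S)-2,2-dimethyl-5-(14-oxopentadecyl)-1,2-oxasilolan-4-yl]acetate A4.
- For it: one carbinol center, the one in A3, is available by asymmetric synthesis without a resolution and controls C4. The neutral radical conditions tolerate the free ketone. On both points it equals or beats the chosen route.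
- Against it: the trans preference of a 5-exo transition state with a substituent on the allylic carbon is usually moderate, so A4 would probably have to be separated from its diastereomer.
- Against it: in A4 the new carbon arrives at the wrong oxidation level. The C–Si bond of A4 must be oxidised to a primary alcohol and then to the acid, the ketone must still be masked before methylenation, and A3 itself needs several steps. Tin residues are a further drawback.
- Comparison: where A4 relies on an open transition state, the chosen route offers a rigid ring with a well-understood facial bias for both centers and a carboxyl that needs no oxidation.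

**Alternative 3:** dirhodium carbene insertion into a benzylic C–H bond.
- Disconnection: the C3–C4 bond, with an aryl group standing in for the carboxyl.
- Forward key step: the carbene from (2S)-1-(4-methoxyphenyl)-15-(2-methyl-1,3-dioxolan-2-yl)pentadecan-2-yl 2-diazoacetate A5 inserts into the benzylic C–H bond and closes the lactone. The product is (4R,5S)-4-(4-methoxyphenyl)-5-[13-(2-methyl-1,3-dioxolan-2-yl)tridecyl]dihydrofuran-2(3H)-one A6.
- For it: the lactone ring, the C3–C4 bond and the second stereocenter are made in one catalytic step from the single carbinol center of A5. In ring construction it is stronger than the chosen route, which closes no ring in its key step.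
- Against it: the cis outcome at C4/C5 is not secured by the mechanism and depends on the catalyst. In the carbene from A5, insertion into the first CH2 of the chain and attack on the electron-rich arene compete with the wanted insertion.
- Against it: the aryl ring of A6 must be degraded to a carboxyl by exhaustive oxidation, which wastes seven carbons and is harsh. The ketal of A6 would also fall in the acid needed later, so the ketone problem returns.
- Comparison: against the route through A5 and A6, the chosen route offers predictable stereocontrol and a carboxyl that is never a surrogate.

Key step: step 9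

Assumption on the chemistry: copper-mediated addition to 8 is taken to occur on the ring face opposite to the tert-butyl group, and since the elution order of the enantiomers of 7 cannot be predicted, a sample of each fraction is correlated before material is committed (Me2CuLi addition, then hydrolysis to 3-hydroxybutanoic acid); the fraction that gives the 2,6-trans adduct and the (S)-acid is 8, and if the adduct proved to be cis the other enantiomer of 7 would be carried forward instead, with nothing else changed.

## Route

Step 1
Reactants: 1 2,2-dimethyl-1,3-dioxane-4,6-dione (Meldrum's acid); 2 trimethyl orthoformate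
Product: 3 5-(methoxymethylidene)-2,2-dimethyl-1,3-dioxane-4,6-dione
Conditions: 2 (5 equiv, neat), reflux, 2 h; evaporate
Reagents that add atoms: none
Why: Knoevenagel-type condensation of the acidic methylene of 1 with the orthoester; loss of two molecules of methanol gives the alkoxymethylidene derivative, a standard preparation.

Step 2
Reactants: 3
Product: 4 5-(hydroxymethylidene)-2,2-dimethyl-1,3-dioxane-4,6-dione
Conditions: 2 M aq HCl, rt, 30 min; filter, dry
Reagents that add atoms: water, O
Why: The methoxymethylidene group is a vinylogous carbonate; addition–elimination of water at the exocyclic carbon under dilute acid exchanges OMe for OH and gives the stable enol form of the formyl compound.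

Step 3
Reactants: 4; 5 pivalaldehyde (2,2-dimethylpropanal)
Product: 7 rac-2-tert-butyl-2H,4H-1,3-dioxin-4-one, via formylketene 6 (not isolated)
Conditions: 5 (5 equiv), toluene, 90–100 °C, pressure vessel, 1 h
Reagents that add atoms: none
Why: Thermal fragmentation of 4 releases acetone and CO2 and gives acylketene 6, which is captured by the C=O of the non-enolisable aldehyde 5 in a hetero-Diels–Alder ([4+2]) cycloaddition, the established route from acylketenes to 1,3-dioxin-4-ones; the excess of 5 should outcompete recapture by the acetone set free, and the acetal carbon forms as a racemate.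

Step 4
Reactants: 7
Product: 8 (2R)-2-tert-butyl-2H,4H-1,3-dioxin-4-one
Conditions: preparative HPLC, cellulose tris(3,5-dimethylphenylcarbamate) on silica, hexane/iPrOH
Reagents that add atoms: none
Why: Resolution by chromatography on a chiral stationary phase; small, UV-active 2-tert-butyl-1,3-dioxin-4-ones are the kind of racemate that polysaccharide phases separate preparatively, and the wanted enantiomer is identified by the correlation described before the steps.

Step 5
Reactants: 9 1,12-dibromododecane; 10 tert-butyl acetoacetate (tert-butyl 3-oxobutanoate)
Product: 11 tert-butyl 2-acetyl-14-bromotetradecanoate (racemic)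
Conditions: 10, NaH (1.05 equiv), THF/DMF, 0 °C; add to 9 (3 equiv), 60 °C
Reagents that add atoms: none
Why: C-Alkylation of the sodium enolate of a β-keto ester with a primary bromide (acetoacetic ester synthesis); the threefold excess of 9 keeps the second bromide from meeting another enolate.

Step 6
Reactants: 11
Product: 13 15-bromopentadecan-2-one, via keto acid 12 (not isolated)
Conditions: TsOH·H2O (10 mol %), toluene, reflux
Reagents that add atoms: none
Why: Acid-catalysed loss of isobutene from the tert-butyl ester gives β-keto acid 12, which decarboxylates at reflux through the usual six-membered transition state; the primary bromide is inert to these non-nucleophilic acidic conditions.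

Step 7
Reactants: 13
Product: 14 2-(13-bromotridecyl)-2-methyl-1,3-dithiane
Conditions: HS(CH2)3SH (1.2 equiv), BF3·OEt2 (0.3 equiv), CH2Cl2, 0 °C → rt
Reagents that add atoms: propane-1,3-dithiol, SCCCS
Why: Lewis acid-catalysed thioketalisation of the ketone; the dithiane withstands the Grignard reagent, the aqueous acid of step 10 and the carboxylation of step 11, which an oxygen ketal (lost in step 10) or a free ketone (carboxylated in step 11) would not.

Step 8
Reactants: 14
Product: 15 [13-(2-methyl-1,3-dithian-2-yl)tridecyl]magnesium bromide (THF solution; titrated and used directly)
Conditions: Mg turnings (1.5 equiv), I2 (cat.), THF, 45 °C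
Reagents that add atoms: magnesium, [Mg]
Why: Oxidative insertion of magnesium into the primary C–Br bond (Grignard formation); the 2,2-disubstituted dithiane has no acidic hydrogen and thioethers do not interfere.

Step 9
Reactants: 8; 15; 16 tert-butyl bromoacetate
Product: 18 tert-butyl 2-[(2R,5S,6S)-2-tert-butyl-6-[13-(2-methyl-1,3-dithian-2-yl)tridecyl]-4-oxo-1,3-dioxan-5-yl]acetate, via magnesium enolate 17 (not isolated)
Conditions: 8, CuBr·SMe2 (15 mol %), THF, −78 °C, 15 (1.3 equiv) added over 1 h; then DMPU (6 equiv), 16 (3 equiv), −78 → −40 °C; aq NH4Cl
Reagents that add atoms: none
Why: Copper-catalysed conjugate addition of a Grignard reagent followed by alkylation of the enolate in the same flask (three-component coupling): 15 transmetalates to a magnesium cuprate, which adds to C6 of 8 (acetal numbering, the β-carbon of the cyclic β-alkoxyacrylate) and releases bromomagnesium enolate 17 while copper returns to the cycle. The closest known reactions are the cuprate additions to enantiopure 2-tert-butyl-1,3-dioxin-4-ones and the trans-selective alkylations of 1,3-dioxan-4-one enolates, run here one after the other as is routine for enones and enoates. No ring closes. The stereocenter at C6 is controlled by the acetal carbon: in the sofa-shaped ring the tert-butyl group blocks one face, so the chain enters anti to it (2,6-trans, 6S). The stereocenter at C5 is controlled by the new C6 substituent, which sits pseudo-axial next to the enolate carbon and sends 16 to the opposite face (5,6-trans, 5S). The step needs 1,4- over 1,2-addition, secured by copper, slow addition and −78 °C; C-alkylation before the enolate decays, secured by the polar cosolvent and the reactive α-bromo ester; and no β-elimination, secured because the C6–O1 bond is a ring bond lying near the nodal plane of the enolate π system and because the mixture stays below −40 °C. The tertiary C5–H of 18 is hindered and should not be deprotonated again, so neither a second alkylation nor epimerisation is expected.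

Step 10
Reactants: 18
Product: 20 (2S,3S)-2-[13-(2-methyl-1,3-dithian-2-yl)tridecyl]-5-oxooxolane-3-carboxylic acid, via hydroxy diacid 19 (not isolated)
Conditions: CF3CO2H/H2O (9:1), 0 °C → rt; evaporate with toluene
Reagents that add atoms: none
Why: Acid hydrolysis of the acylal and acidolysis of the tert-butyl ester give hydroxy diacid 19, whose hydroxyl closes onto the CH2CO2H arm (5-exo-trig lactonisation; the other carboxyl could only give a β-lactone). No bond to either stereocenter is broken, so the 5,6-trans acetal becomes the 4,5-cis lactone, and the water taken up in the hydrolysis is returned on lactonisation. The dithiane meets no thiophile under these conditions and should survive the short exposure at room temperature.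

Step 11
Reactants: 20
Product: 21 (2S,3S)-2-[13-(2-methyl-1,3-dithian-2-yl)tridecyl]-5-oxooxolane-3,4-dicarboxylic acid (mixture of epimers at oxolane C4; used crude)
Conditions: MeOMgOCO2Me (2 M in DMF, 30 equiv), 130 °C; then cold 2 M HCl, EtOAc extraction
Reagents that add atoms: methoxymagnesium methyl carbonate, COC(=O)O[Mg]OC
Why: Stiles carboxylation: the magnesium methyl carbonate reagent carboxylates the lactone α-carbon (lactone C3) and holds the product as a magnesium chelate; the neighbouring carboxylate is not enolised under these conditions, and the masked ketone cannot be carboxylated.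

Step 12
Reactants: 21; 22 formaldehyde
Product: 24 (2S,3S)-4-methylidene-2-[13-(2-methyl-1,3-dithian-2-yl)tridecyl]-5-oxooxolane-3-carboxylic acid, via Mannich base 23 (not isolated)
Conditions: 22 (37% aq), PhNHMe, NaOAc, AcOH, rt, 2 h
Reagents that add atoms: none
Why: Mannich reaction of the malonic half-acid with the iminium ion from 22 and N-methylaniline gives amino diacid 23, which loses CO2 and the amine in a decarboxylative elimination to the exocyclic alkene; the buffered, weakly acidic medium keeps base away from the now acidic C4–H.

Step 13
Reactants: 24
Product: 25 allo-pertusaric acid, (2S,3S)-4-methylidene-5-oxo-2-(14-oxopentadecyl)oxolane-3-carboxylic acid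
Conditions: PhI(OCOCF3)2 (1.5 equiv), MeCN/H2O (9:1), 0 °C → rt, 15 min
Reagents that add atoms: water, O
Why: Oxidative dethioketalisation with a trivalent iodine reagent: sulfur is by far the most easily oxidised site, the sulfonium intermediate is opened by water and the dithiol unit leaves as the cyclic disulfide, so no free thiol meets the Michael acceptor; the electron-poor methylene lactone, the acid and both stereocenters should be untouched by the brief, weakly acidic conditions.

## Compound list

1 | 2,2-dimethyl-1,3-dioxane-4,6-dione (Meldrum's acid) | CC1(C)OC(=O)CC(=O)O1 | starting material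
2 | trimethyl orthoformate | COC(OC)OC | starting material
3 | 5-(methoxymethylidene)-2,2-dimethyl-1,3-dioxane-4,6-dione | COC=C1C(=O)OC(C)(C)OC1=O | intermediate
4 | 5-(hydroxymethylidene)-2,2-dimethyl-1,3-dioxane-4,6-dione | OC=C1C(=O)OC(C)(C)OC1=O | intermediate
5 | pivalaldehyde | CC(C)(C)C=O | starting material
6 | formylketene (3-oxoprop-1-en-1-one) | O=CC=C=O | intermediate (not isolated)
7 | rac-2-tert-butyl-2H,4H-1,3-dioxin-4-one | CC(C)(C)C1OC=CC(=O)O1 | intermediate
8 | (2R)-2-tert-butyl-2H,4H-1,3-dioxin-4-one | CC(C)(C)[C@@H]1OC=CC(=O)O1 | intermediate
9 | 1,12-dibromododecane | BrCCCCCCCCCCCCBr | starting material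
10 | tert-butyl acetoacetate | CC(=O)CC(=O)OC(C)(C)C | starting material
11 | tert-butyl 2-acetyl-14-bromotetradecanoate (racemic) | CC(=O)C(CCCCCCCCCCCCBr)C(=O)OC(C)(C)C | intermediate
12 | 2-acetyl-14-bromotetradecanoic acid (racemic) | CC(=O)C(CCCCCCCCCCCCBr)C(=O)O | intermediate (not isolated)
13 | 15-bromopentadecan-2-one | CC(=O)CCCCCCCCCCCCCBr | intermediate
14 | 2-(13-bromotridecyl)-2-methyl-1,3-dithiane | CC1(CCCCCCCCCCCCCBr)SCCCS1 | intermediate
15 | [13-(2-methyl-1,3-dithian-2-yl)tridecyl]magnesium bromide | Br[Mg]CCCCCCCCCCCCCC1(C)SCCCS1 | intermediate
16 | tert-butyl bromoacetate | BrCC(=O)OC(C)(C)C | starting material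
17 | bromomagnesium (2R,6S)-2-tert-butyl-6-[13-(2-methyl-1,3-dithian-2-yl)tridecyl]-6H-1,3-dioxin-4-olate | CC(C)(C)[C@@H]1O[C@@H](CCCCCCCCCCCCCC2(C)SCCCS2)C=C(O[Mg]Br)O1 | intermediate (not isolated)
18 | tert-butyl 2-[(2R,5S,6S)-2-tert-butyl-6-[13-(2-methyl-1,3-dithian-2-yl)tridecyl]-4-oxo-1,3-dioxan-5-yl]acetate | CC(C)(C)[C@@H]1O[C@@H](CCCCCCCCCCCCCC2(C)SCCCS2)[C@H](CC(=O)OC(C)(C)C)C(=O)O1 | intermediate
19 | (2S)-2-[(1S)-1-hydroxy-14-(2-methyl-1,3-dithian-2-yl)tetradecyl]butanedioic acid | O[C@@H](CCCCCCCCCCCCCC1(C)SCCCS1)[C@H](CC(=O)O)C(=O)O | intermediate (not isolated)
20 | (2S,3S)-2-[13-(2-methyl-1,3-dithian-2-yl)tridecyl]-5-oxooxolane-3-carboxylic acid | C1C(=O)O[C@@H](CCCCCCCCCCCCCC2(C)SCCCS2)[C@H]1C(=O)O | intermediate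
21 | (2S,3S)-2-[13-(2-methyl-1,3-dithian-2-yl)tridecyl]-5-oxooxolane-3,4-dicarboxylic acid (C4 epimers) | OC(=O)C1C(=O)O[C@@H](CCCCCCCCCCCCCC2(C)SCCCS2)[C@H]1C(=O)O | intermediate
22 | formaldehyde | C=O | starting material
23 | (2S,3S)-4-{[methyl(phenyl)amino]methyl}-2-[13-(2-methyl-1,3-dithian-2-yl)tridecyl]-5-oxooxolane-3,4-dicarboxylic acid (C4 epimers) | CN(CC1(C(=O)O)C(=O)O[C@@H](CCCCCCCCCCCCCC2(C)SCCCS2)[C@H]1C(=O)O)c1ccccc1 | intermediate (not isolated)
24 | (2S,3S)-4-methylidene-2-[13-(2-methyl-1,3-dithian-2-yl)tridecyl]-5-oxooxolane-3-carboxylic acid | C=C1C(=O)O[C@@H](CCCCCCCCCCCCCC2(C)SCCCS2)[C@H]1C(=O)O | intermediate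
25 | allo-pertusaric acid, (2S,3S)-4-methylidene-5-oxo-2-(14-oxopentadecyl)oxolane-3-carboxylic acid | C=C1C(=O)O[C@@H](CCCCCCCCCCCCCC(C)=O)[C@H]1C(=O)O | target

## Step count and least certain steps

Total: 13 steps. Longest linear sequence: 9 steps (steps 1–4 and 9–13 from 1; equally steps 5–13 from 9).

**Step 9 (key step).**
- Risk: the Grignard reagent may attack the acylal carbonyl directly before copper transfers the chain.
- Risk: the aggregated magnesium enolate may alkylate slowly, so that on warming it opens by loss of the ring oxygen or is merely protonated on work-up.
- Risk: facial selectivity at C5 could be eroded if the alkylation needs higher temperature.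
- Fallback: the two bond formations are separated. 8 and 15 are combined under the same copper catalysis, but the enolate 17 is quenched with aqueous NH4Cl at −78 °C to give (2R,6S)-2-tert-butyl-6-[13-(2-methyl-1,3-dithian-2-yl)tridecyl]-1,3-dioxan-4-one F1, which is isolated. F1 is deprotonated with LiN(iPr)2 in THF at −78 °C, and the lithium enolate, which is more reactive and better defined, is alkylated with 16 in the presence of DMPU. The fallback sets out from 8 and 15 and returns at 18.

**Step 3.**
- Risk: capture of the acylketene by the hindered, volatile aldehyde may lose out to recapture by the acetone set free or to self-condensation of the ketene.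
- Fallback: the saturated ring is made first and the double bond is introduced afterwards. 3-Hydroxypropanoic acid is acetalised with 5 (TsOH cat., CH2Cl2, molecular sieves) to rac-2-tert-butyl-1,3-dioxan-4-one F2. Its lithium enolate (LiN(iPr)2, THF, −78 °C) is selenenylated with PhSeBr to 2-tert-butyl-5-(phenylselanyl)-1,3-dioxan-4-one F3. Oxidation of F3 with H2O2 and syn-elimination of the selenoxide gives 7. The fallback sets out from 5 and returns at 7.

**Step 4.**
- Risk: separation or loading capacity on the chiral phase may be insufficient at the scale needed, and half of the material is lost in any case.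
- Fallback: the resolution is moved to the first intermediate with a salt-forming group. Racemic 7 is taken through steps 9 and 10 unchanged, giving rac-tert-butyl 2-[(2R,5S,6S)-2-tert-butyl-6-[13-(2-methyl-1,3-dithian-2-yl)tridecyl]-4-oxo-1,3-dioxan-5-yl]acetate F4 and then rac-(2S,3S)-2-[13-(2-methyl-1,3-dithian-2-yl)tridecyl]-5-oxooxolane-3-carboxylic acid F5. F5 is crystallised with one enantiomer of 1-phenylethylamine to 1-phenylethylammonium (2S,3S)-2-[13-(2-methyl-1,3-dithian-2-yl)tridecyl]-5-oxooxolane-3-carboxylate F6. Which enantiomer of the amine gives the less soluble salt of the wanted acid has to be found by trial. Acidification of F6 with cold dilute HCl releases 20. The fallback sets out from 7 and returns at 20.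

**Step 10.**
- Risk: in the strong acid the dithiane may open reversibly and hand its dithiol unit to the pivalaldehyde set free, which would unmask the ketone before the carboxylation of step 11.
- Fallback: the aldehyde is removed before any acid is applied. 18 is opened with LiOH in aqueous THF at 0 °C → rt, where hydroxide attacks the acylal carbonyl and the hemiacetal releases pivalaldehyde; extraction of the aldehyde and acidification to pH 4 give (2S)-4-tert-butoxy-2-[(1S)-1-hydroxy-14-(2-methyl-1,3-dithian-2-yl)tetradecyl]-4-oxobutanoic acid F7. F7 is then treated with CF3CO2H in CH2Cl2, which cleaves the tert-butyl ester and closes the lactone. The fallback sets out from 18 and returns at 20.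

**Step 11.**
- Risk: carboxylation at the hindered lactone α-carbon next to the cis carboxylate may be slow, and prolonged heating in the basic medium could lead to epimerisation at C4 towards the more stable trans acid or to decomposition.
- Fallback: the activating carboxyl is replaced by a formyl group introduced at room temperature. 20 is treated with NaH (3 equiv) and HCO2Et in THF to give, after acidification, (2S,3S)-4-(hydroxymethylidene)-2-[13-(2-methyl-1,3-dithian-2-yl)tridecyl]-5-oxooxolane-3-carboxylic acid F8. Heating the sodium salt of F8 with 22 (as paraformaldehyde) in THF brings about aldol addition, formyl transfer to oxygen and loss of formate, which installs the methylene. The fallback sets out from 20 and returns at 24.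

**Step 13.**
- Risk: sulfur-containing fragments may add to the Michael acceptor if the oxidant is consumed too slowly, or cleavage of the thioketal may be incomplete.
- Fallback: the ketone is unmasked before the alkene exists. 21 is treated with PhI(OCOCF3)2 in aqueous MeCN to give (2S,3S)-5-oxo-2-(14-oxopentadecyl)oxolane-3,4-dicarboxylic acid F9. F9 is then submitted to the conditions of step 12, where the malonic half-acid should react far faster than a simple methyl ketone. The fallback sets out from 21 and returns at 25.

## Further compounds

F1 | step 9 | (2R,6S)-2-tert-butyl-6-[13-(2-methyl-1,3-dithian-2-yl)tridecyl]-1,3-dioxan-4-one | CC(C)(C)[C@@H]1O[C@@H](CCCCCCCCCCCCCC2(C)SCCCS2)CC(=O)O1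
F2 | step 3 | rac-2-tert-butyl-1,3-dioxan-4-one | CC(C)(C)C1OCCC(=O)O1
F3 | step 3 | 2-tert-butyl-5-(phenylselanyl)-1,3-dioxan-4-one (racemic, mixture of diastereomers) | CC(C)(C)C1OCC([Se]c2ccccc2)C(=O)O1
F4 | step 4 | rac-tert-butyl 2-[(2R,5S,6S)-2-tert-butyl-6-[13-(2-methyl-1,3-dithian-2-yl)tridecyl]-4-oxo-1,3-dioxan-5-yl]acetate (both enantiomers) | CC(C)(C)[C@@H]1O[C@@H](CCCCCCCCCCCCCC2(C)SCCCS2)[C@H](CC(=O)OC(C)(C)C)C(=O)O1.CC(C)(C)[C@H]1O[C@H](CCCCCCCCCCCCCC2(C)SCCCS2)[C@@H](CC(=O)OC(C)(C)C)C(=O)O1
F5 | step 4 | rac-(2S,3S)-2-[13-(2-methyl-1,3-dithian-2-yl)tridecyl]-5-oxooxolane-3-carboxylic acid (both enantiomers) | C1C(=O)O[C@@H](CCCCCCCCCCCCCC2(C)SCCCS2)[C@H]1C(=O)O.C1C(=O)O[C@H](CCCCCCCCCCCCCC2(C)SCCCS2)[C@@H]1C(=O)O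
F6 | step 4 | 1-phenylethylammonium (2S,3S)-2-[13-(2-methyl-1,3-dithian-2-yl)tridecyl]-5-oxooxolane-3-carboxylate (one enantiomer of the amine, its configuration not encoded in the SMILES) | CC([NH3+])c1ccccc1.C1C(=O)O[C@@H](CCCCCCCCCCCCCC2(C)SCCCS2)[C@H]1C(=O)[O-]
F7 | step 10 | (2S)-4-tert-butoxy-2-[(1S)-1-hydroxy-14-(2-methyl-1,3-dithian-2-yl)tetradecyl]-4-oxobutanoic acid | O[C@@H](CCCCCCCCCCCCCC1(C)SCCCS1)[C@H](CC(=O)OC(C)(C)C)C(=O)O
F8 | step 11 | (2S,3S)-4-(hydroxymethylidene)-2-[13-(2-methyl-1,3-dithian-2-yl)tridecyl]-5-oxooxolane-3-carboxylic acid | OC=C1C(=O)O[C@@H](CCCCCCCCCCCCCC2(C)SCCCS2)[C@H]1C(=O)O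
F9 | step 13 | (2S,3S)-5-oxo-2-(14-oxopentadecyl)oxolane-3,4-dicarboxylic acid (C4 epimers) | OC(=O)C1C(=O)O[C@@H](CCCCCCCCCCCCCC(C)=O)[C@H]1C(=O)O
A1 | alternative 1 | bicyclo[3.2.0]hept-2-en-6-one (racemic, cis-fused) | O=C1CC2C=CCC12
A2 | alternative 1 | (1S,5R)-2-oxabicyclo[3.3.0]oct-6-en-3-one | C1C(=O)O[C@@H](CC=C2)[C@H]12
A3 | alternative 2 | tert-butyl (2E,4S)-4-{[(bromomethyl)dimethylsilyl]oxy}-18-oxononadec-2-enoate | BrC[Si](C)(C)O[C@@H](CCCCCCCCCCCCCC(C)=O)/C=C/C(=O)OC(C)(C)C
A4 | alternative 2 | tert-butyl 2-[(4S,5S)-2,2-dimethyl-5-(14-oxopentadecyl)-1,2-oxasilolan-4-yl]acetate | C[Si]1(C)O[C@@H](CCCCCCCCCCCCCC(C)=O)[C@H](CC(=O)OC(C)(C)C)C1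
A5 | alternative 3 | (2S)-1-(4-methoxyphenyl)-15-(2-methyl-1,3-dioxolan-2-yl)pentadecan-2-yl 2-diazoacetate | [N-]=[N+]=CC(=O)O[C@@H](CCCCCCCCCCCCCC1(C)OCCO1)Cc1ccc(OC)cc1
A6 | alternative 3 | (4R,5S)-4-(4-methoxyphenyl)-5-[13-(2-methyl-1,3-dioxolan-2-yl)tridecyl]dihydrofuran-2(3H)-one | C1C(=O)O[C@@H](CCCCCCCCCCCCCC3(C)OCCO3)[C@H]1c2ccc(OC)cc2
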